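**Retrosynthetic overview**

1. The target is a chain of three trans-2-aryl-3-aryl-2,3-dihydrobenzofurans, each numbered O-1, C-2, C-3, C-3a, C-4 to C-7, C-7a. Benzo ring A carries the (E)-3,4-dihydroxystyryl group at C-4 and its C-3 is bonded to C-4 of benzo ring B; C-3 of the ring-B heterocycle is bonded to C-4 of benzo ring C; C-3 of the ring-C heterocycle carries ring D (3,5-dihydroxyphenyl). All ten phenols travel as benzyl ethers.
2. Endgame: global debenzylation, preceded by Horner–Wadsworth–Emmons formation of the stilbene from the ring-A 4-carbaldehyde.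
3. Each heterocycle is cut at O-1–C-7a and C-2–C-3 in one operation, back to 4-(benzyloxy)benzaldehyde and a diarylmethane with fluorine on C-7a. The feature that allows this: C-3 is bonded to C-3a of its own benzo ring and to C-4 of the next ring, so before closure it is an acidic Ar–CH2–Ar carbon; and O-1 sits on C-7a, the ring carbon ortho to C-3a, where fluoride can leave to the C-2 alkoxide.
4. All three fluoro-diarylmethanes come from one aryl bromide, the (R,R)-butane-2,3-diol acetal of 5-(benzyloxy)-2-bromo-3-fluorobenzaldehyde, by Negishi coupling with a benzylic zinc halide. That zinc reagent is made from 3,5-bis(benzyloxy)benzyl bromide (ring C) or from the 4-(chloromethyl) compound obtained by reduction and chlorination of the 4-carbaldehyde of the ring made before (rings B and A). The acetal is the masked aldehyde for the next link and the chiral handle for the absolute configuration.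
5. Order of ring formation: heterocycle on ring C (step 5), on ring B (step 10), on ring A (step 14).

Key step: step 14

Remark: 3-fluoro-5-hydroxybenzaldehyde, (2R,3R)-butane-2,3-diol, 3,5-bis(benzyloxy)benzyl bromide, 4-(benzyloxy)benzaldehyde and 3,4-bis(benzyloxy)benzyl chloride are taken as purchasable.

Abbreviations in names: ArF = 4-(benzyloxy)-2-[(4R,5R)-4,5-dimethyl-1,3-dioxolan-2-yl]-6-fluorophenyl; DBF-1 = (2R,3R)-6-(benzyloxy)-2-[4-(benzyloxy)phenyl]-3-[3,5-bis(benzyloxy)phenyl]-2,3-dihydro-1-benzofuran-4-yl; DBF-2 = (2S,3S)-6-(benzyloxy)-2-[4-(benzyloxy)phenyl]-3-(DBF-1)-2,3-dihydro-1-benzofuran-4-yl; DBF-3 = (2R,3R)-6-(benzyloxy)-2-[4-(benzyloxy)phenyl]-3-(DBF-2)-2,3-dihydro-1-benzofuran-4-yl.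

**Route**

Step 1
Reactants: 1 3-fluoro-5-hydroxybenzaldehyde
Product: 2 3-(benzyloxy)-5-fluorobenzaldehyde
Conditions: BnBr, K2CO3, DMF, rt
Reagents that add atoms: benzyl bromide, BrCc1ccccc1
Why: Williamson ether synthesis of the phenol with a primary benzylic bromide; no stereocentre is formed.

Step 2
Reactants: 2 3-(benzyloxy)-5-fluorobenzaldehyde
Product: 3 5-(benzyloxy)-2-bromo-3-fluorobenzaldehyde
Conditions: NBS, MeCN, 0 °C → rt, dark
Reagents that add atoms: N-bromosuccinimide, O=C1CCC(=O)N1Br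
Why: electrophilic aromatic bromination should go para to the benzyloxy group, that is to the position between CHO and F, as in the bromination of other 3-alkoxybenzaldehydes; no stereocentre is formed.

Step 3
Reactants: 3 5-(benzyloxy)-2-bromo-3-fluorobenzaldehyde, 4 (2R,3R)-butane-2,3-diol
Product: 5 (4R,5R)-2-[5-(benzyloxy)-2-bromo-3-fluorophenyl]-4,5-dimethyl-1,3-dioxolane
Conditions: p-TsOH (cat.), toluene, reflux, Dean–Stark trap
Reagents that add atoms: none
Why: acid-catalysed acetalisation with azeotropic removal of water; the two stereocentres come unchanged from the diol and the acetal carbon is not stereogenic because the diol is C2-symmetric.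

Step 4
Reactants: 5 (4R,5R)-2-[5-(benzyloxy)-2-bromo-3-fluorophenyl]-4,5-dimethyl-1,3-dioxolane, 6 3,5-bis(benzyloxy)benzyl bromide
Product: 8 (ArF)[3,5-bis(benzyloxy)phenyl]methane, via benzylzinc bromide 7 (not isolated)
Conditions: 6, Zn dust, LiCl, THF, 0 °C → rt; then 5, Pd(OAc)2 (cat.), SPhos (cat.), THF, 50 °C
Reagents that add atoms: none
Why: LiCl-assisted insertion of zinc into the benzylic C–Br bond followed by Negishi coupling with the di-ortho-substituted aryl bromide under zerovalent palladium/SPhos catalysis (generated in the flask from Pd(OAc)2) should give the diarylmethane, the C–F bond, the acetal and the benzyl ethers being inert to the organozinc; no stereocentre is formed.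

Step 5
Reactants: 8 (ArF)[3,5-bis(benzyloxy)phenyl]methane, 9 4-(benzyloxy)benzaldehyde
Product: 12 (4R,5R)-2-(DBF-1)-4,5-dimethyl-1,3-dioxolane, via diarylmethylpotassium 10 (not isolated), via potassium alkoxide 11 (not isolated)
Conditions: LiN(iPr)2, KOtBu, THF, −78 °C; 9, −78 °C; 18-crown-6, −78 → 45 °C
Reagents that add atoms: none
Why: Proposed new method: the mixed lithium–potassium amide should remove a proton from the doubly benzylic CH2 of 8 (the most acidic C–H, its potassium held by the ortho fluorine and the dioxolane oxygens), carbanion 10 adds to the non-enolisable aldehyde 9, and alkoxide 11 displaces the ortho fluoride by intramolecular SNAr; because addition of this hindered, stabilised carbanion is reversible, the slower ring closure should select the trans-2,3-diaryl ring, and the (4R,5R)-dioxolane makes the (2R,3R) and (2S,3S) trans products diastereomers, of which the (2R,3R) isomer 12 is taken on after chromatographic separation whatever bias the acetal exerts; the closest known reactions are the one-pot benzylic deprotonation/addition/SNAr sequences of 2-fluorotoluenes and 2-fluoro-3-picoline with nitriles or N-silyl aldimines that give indoles and azaindolines, the benzylic metalation of fluorotoluenes with LiN(iPr)2/KOtBu, and the alkoxide SNAr closure of 2-(2-fluoroaryl)ethanols to 2,3-dihydrobenzofurans.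

Step 6
Reactants: 12 (4R,5R)-2-(DBF-1)-4,5-dimethyl-1,3-dioxolane
Product: 13 (2R,3R)-6-(benzyloxy)-2-[4-(benzyloxy)phenyl]-3-[3,5-bis(benzyloxy)phenyl]-2,3-dihydro-1-benzofuran-4-carbaldehyde
Conditions: 2 M HCl, THF, 40 °C
Reagents that add atoms: water, O
Why: acid-catalysed acetal hydrolysis; the trans ring is the thermodynamic isomer and its stereocentres should not be touched by dilute aqueous acid.

Step 7
Reactants: 13 (2R,3R)-6-(benzyloxy)-2-[4-(benzyloxy)phenyl]-3-[3,5-bis(benzyloxy)phenyl]-2,3-dihydro-1-benzofuran-4-carbaldehyde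
Product: 14 (DBF-1)methanol
Conditions: NaBH4, THF/MeOH, 0 °C
Reagents that add atoms: none
Why: borohydride reduction of an aryl aldehyde to the primary benzylic alcohol; no stereocentre is formed and the ring stereocentres are not involved.

Step 8
Reactants: 14 (DBF-1)methanol
Product: 15 chloro(DBF-1)methane, that is (2R,3R)-6-(benzyloxy)-2-[4-(benzyloxy)phenyl]-3-[3,5-bis(benzyloxy)phenyl]-4-(chloromethyl)-2,3-dihydro-1-benzofuran
Conditions: PPh3, N-chlorosuccinimide, THF, 0 °C; then 14, 0 °C → rt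
Reagents that add atoms: N-chlorosuccinimide, O=C1CCC(=O)N1Cl
Why: Appel-type chlorination of a primary benzylic alcohol with the preformed chlorophosphonium salt, under neutral conditions that leave the acid-sensitive dihydrobenzofuran and the benzyl ethers alone; no stereocentre is formed.

Step 9
Reactants: 15 chloro(DBF-1)methane, 5 (4R,5R)-2-[5-(benzyloxy)-2-bromo-3-fluorophenyl]-4,5-dimethyl-1,3-dioxolane
Product: 17 (ArF)(DBF-1)methane, via benzylic zinc chloride 16 (not isolated)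
Conditions: 15, Zn dust, LiCl, THF, rt; then 5, Pd(OAc)2 (cat.), SPhos (cat.), THF, 50 °C
Reagents that add atoms: none
Why: LiCl-assisted zinc insertion into the benzylic C–Cl bond and Negishi coupling with aryl bromide 5 under zerovalent palladium/SPhos catalysis, as in step 4; the organozinc is not basic enough to touch the ring C-3–H, so the two ring stereocentres are kept and no new one is formed.

Step 10
Reactants: 17 (ArF)(DBF-1)methane, 9 4-(benzyloxy)benzaldehyde
Product: 21 (2S,3S)-6-(benzyloxy)-2-[4-(benzyloxy)phenyl]-3-(DBF-1)-2,3-dihydro-1-benzofuran-4-carbaldehyde, via diarylmethylpotassium 18 (not isolated), via potassium alkoxide 19 (not isolated), via dioxolane 20 (not isolated)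
Conditions: LiN(iPr)2, KOtBu, THF, −78 °C; 9, −78 °C; 18-crown-6, −78 → 45 °C; then 2 M HCl, THF, rt
Reagents that add atoms: water, O
Why: Proposed new method: the same cascade as in step 5 (metalation of the CH2 of 17, reversible addition of carbanion 18 to 9, SNAr closure of alkoxide 19, closest known reactions as named there) should close the ring trans, and its sense relative to the first ring should be fixed in the ring-closing transition state, where the small H on the new C-3 lies in the plane of ring C pointing to the neighbouring C-3 and the dioxolane-bearing ring B therefore takes the face of ring C opposite to ring D, which corresponds to (2S,3S); the acid work-up unmasks the aldehyde.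

Step 11
Reactants: 21 (2S,3S)-6-(benzyloxy)-2-[4-(benzyloxy)phenyl]-3-(DBF-1)-2,3-dihydro-1-benzofuran-4-carbaldehyde
Product: 22 (DBF-2)methanol
Conditions: NaBH4, THF/MeOH, 0 °C
Reagents that add atoms: none
Why: borohydride reduction of the aryl aldehyde as in step 7; the four ring stereocentres are not involved.

Step 12
Reactants: 22 (DBF-2)methanol
Product: 23 chloro(DBF-2)methane
Conditions: PPh3, N-chlorosuccinimide, THF, 0 °C; then 22, 0 °C → rt
Reagents that add atoms: N-chlorosuccinimide, O=C1CCC(=O)N1Cl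
Why: Appel-type chlorination of the primary benzylic alcohol as in step 8; no stereocentre is formed or touched.

Step 13
Reactants: 23 chloro(DBF-2)methane, 5 (4R,5R)-2-[5-(benzyloxy)-2-bromo-3-fluorophenyl]-4,5-dimethyl-1,3-dioxolane
Product: 25 (ArF)(DBF-2)methane, via benzylic zinc chloride 24 (not isolated)
Conditions: 23, Zn dust, LiCl, THF, rt; then 5, Pd(OAc)2 (cat.), SPhos (cat.), THF, 50 °C
Reagents that add atoms: none
Why: zinc insertion and Negishi coupling with aryl bromide 5 under zerovalent palladium/SPhos catalysis as in step 9; the four ring stereocentres are not involved.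

Step 14
Reactants: 25 (ArF)(DBF-2)methane, 9 4-(benzyloxy)benzaldehyde
Product: 29 (2R,3R)-6-(benzyloxy)-2-[4-(benzyloxy)phenyl]-3-(DBF-2)-2,3-dihydro-1-benzofuran-4-carbaldehyde, via diarylmethylpotassium 26 (not isolated), via potassium alkoxide 27 (not isolated), via dioxolane 28 (not isolated)
Conditions: LiN(iPr)2, KOtBu, THF, −78 °C; 9, −78 °C; 18-crown-6, −78 → 45 °C; then 2 M HCl, THF, rt
Reagents that add atoms: water, O
Why: Proposed new method: the mixed lithium–potassium amide removes a proton from the CH2 between rings A and B of 25, carbanion 26 adds to the non-enolisable aldehyde 9 and so forms the C-2–C-3 bond, and the potassium alkoxide 27 then attacks C-7a of ring A and expels fluoride, which forms the O-1–C-7a bond, the acid work-up only unmasking the aldehyde. The closest known reactions are the one-pot benzylic deprotonation/addition/SNAr sequences of 2-fluorotoluenes and 2-fluoro-3-picoline with nitriles or N-silyl aldimines that give indoles and azaindolines, the benzylic metalation of fluorotoluenes with LiN(iPr)2/KOtBu, and the alkoxide SNAr closure of 2-(2-fluoroaryl)ethanols to 2,3-dihydrobenzofurans; new here are the oxygen nucleophile in the cascade and the diarylmethane substrate. One ring is closed, the five-membered ring, by intramolecular SNAr (5-exo-trig attack of O on the C-7a=C-7 bond through an anionic σ-adduct) after an intermolecular C–C bond formation. C-2 and C-3 should come out trans because addition of the hindered, stabilised carbanion is reversible under potassium/crown ether conditions and the slower ring closure passes through the transition state with the two aryl groups on opposite faces of the forming ring; the sense at C-3 is fixed by the neighbouring ring, since the small H on the new C-3 lies in the plane of ring B pointing to C-3 of the ring-B heterocycle, ring A and C-2 then lie above and below ring B, and ring A with its ortho dioxolane takes the face away from ring C, which corresponds to (2R,3R). The step needs site selectivity in the metalation and regioselectivity in the ring closure: the secondary diarylmethane CH2 is more acidic and more accessible than the tertiary C-3–H groups of the two existing rings and than the ring C–H next to fluorine, to which the amine-equilibrated amide base does not commit, and only ring A carries a leaving group ortho to the carbon that bears the alkoxide side chain. One equivalent of base is used, so that it ends as KF when the ring closes and no strong base remains beside the product.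

Step 15
Reactants: 30 3,4-bis(benzyloxy)benzyl chloride
Product: 31 diethyl [3,4-bis(benzyloxy)benzyl]phosphonate
Conditions: P(OEt)3, 140 °C
Reagents that add atoms: triethyl phosphite, CCOP(OCC)OCC
Why: Michaelis–Arbuzov reaction of a benzylic chloride; no stereocentre is formed.

Step 16
Reactants: 29 (2R,3R)-6-(benzyloxy)-2-[4-(benzyloxy)phenyl]-3-(DBF-2)-2,3-dihydro-1-benzofuran-4-carbaldehyde, 31 diethyl [3,4-bis(benzyloxy)benzyl]phosphonate
Product: 33 1,2-bis(benzyloxy)-4-[(E)-2-(DBF-3)ethenyl]benzene, via potassium phosphonate 32 (not isolated)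
Conditions: 31, KOtBu, THF, 0 °C; 29, 0 °C → rt
Reagents that add atoms: none
Why: Horner–Wadsworth–Emmons olefination with a benzylic phosphonate anion should give the (E)-stilbene; the base is consumed by the phosphonate before the aldehyde is added, so the ring C-3–H groups do not meet free alkoxide.

Step 17
Reactants: 33 1,2-bis(benzyloxy)-4-[(E)-2-(DBF-3)ethenyl]benzene
Product: 34 4-[(E)-2-{(2R,3R)-6-hydroxy-2-(4-hydroxyphenyl)-3-[(2S,3S)-6-hydroxy-2-(4-hydroxyphenyl)-3-{(2R,3R)-3-(3,5-dihydroxyphenyl)-6-hydroxy-2-(4-hydroxyphenyl)-2,3-dihydro-1-benzofuran-4-yl}-2,3-dihydro-1-benzofuran-4-yl]-2,3-dihydro-1-benzofuran-4-yl}ethenyl]benzene-1,2-diol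
Conditions: BCl3, pentamethylbenzene, CH2Cl2, −78 °C; then H2O
Reagents that add atoms: none
Why: Lewis-acid debenzylation in which pentamethylbenzene traps each benzyl cation, a method that should spare the stilbene and the benzylic ring ethers at −78 °C; no stereocentre is touched.

**Compound list**

1 | 3-fluoro-5-hydroxybenzaldehyde | O=Cc1cc(O)cc(F)c1 | starting material
2 | 3-(benzyloxy)-5-fluorobenzaldehyde | O=Cc1cc(OCc2ccccc2)cc(F)c1 | intermediate
3 | 5-(benzyloxy)-2-bromo-3-fluorobenzaldehyde | O=Cc1cc(OCc2ccccc2)cc(F)c1Br | intermediate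
4 | (2R,3R)-butane-2,3-diol | C[C@@H](O)[C@@H](C)O | starting material
5 | (4R,5R)-2-[5-(benzyloxy)-2-bromo-3-fluorophenyl]-4,5-dimethyl-1,3-dioxolane | Brc1c(F)cc(OCc2ccccc2)cc1C1O[C@H](C)[C@@H](C)O1 | intermediate
6 | 3,5-bis(benzyloxy)benzyl bromide | BrCc1cc(OCc2ccccc2)cc(OCc2ccccc2)c1 | starting material
7 | [3,5-bis(benzyloxy)benzyl]zinc bromide | Br[Zn]Cc1cc(OCc2ccccc2)cc(OCc2ccccc2)c1 | intermediate
8 | (ArF)[3,5-bis(benzyloxy)phenyl]methane | Fc1cc(OCc9ccccc9)cc(C2O[C@H](C)[C@@H](C)O2)c1Cc1cc(OCc9ccccc9)cc(OCc9ccccc9)c1 | intermediate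
9 | 4-(benzyloxy)benzaldehyde | O=Cc1ccc(OCc2ccccc2)cc1 | starting material
10 | potassium (ArF)[3,5-bis(benzyloxy)phenyl]methanide | [K+].Fc1cc(OCc9ccccc9)cc(C2O[C@H](C)[C@@H](C)O2)c1[CH-]c1cc(OCc9ccccc9)cc(OCc9ccccc9)c1 | intermediate
11 | potassium 1-[4-(benzyloxy)phenyl]-2-(ArF)-2-[3,5-bis(benzyloxy)phenyl]ethan-1-olate (interconverting diastereomers at C-1 and C-2) | [K+].[O-]C(c1ccc(OCc9ccccc9)cc1)C(c1cc(OCc9ccccc9)cc(OCc9ccccc9)c1)c1c(F)cc(OCc9ccccc9)cc1C1O[C@H](C)[C@@H](C)O1 | intermediate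
12 | (4R,5R)-2-(DBF-1)-4,5-dimethyl-1,3-dioxolane | C1(c2cc(OCc9ccccc9)cc3c2[C@@H](c2cc(OCc9ccccc9)cc(OCc9ccccc9)c2)[C@H](c2ccc(OCc9ccccc9)cc2)O3)O[C@H](C)[C@@H](C)O1 | intermediate
13 | (2R,3R)-6-(benzyloxy)-2-[4-(benzyloxy)phenyl]-3-[3,5-bis(benzyloxy)phenyl]-2,3-dihydro-1-benzofuran-4-carbaldehyde | O=Cc2cc(OCc9ccccc9)cc3c2[C@@H](c2cc(OCc9ccccc9)cc(OCc9ccccc9)c2)[C@H](c2ccc(OCc9ccccc9)cc2)O3 | intermediate
14 | (DBF-1)methanol | OCc2cc(OCc9ccccc9)cc3c2[C@@H](c2cc(OCc9ccccc9)cc(OCc9ccccc9)c2)[C@H](c2ccc(OCc9ccccc9)cc2)O3 | intermediate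
15 | chloro(DBF-1)methane, (2R,3R)-6-(benzyloxy)-2-[4-(benzyloxy)phenyl]-3-[3,5-bis(benzyloxy)phenyl]-4-(chloromethyl)-2,3-dihydro-1-benzofuran | ClCc2cc(OCc9ccccc9)cc3c2[C@@H](c2cc(OCc9ccccc9)cc(OCc9ccccc9)c2)[C@H](c2ccc(OCc9ccccc9)cc2)O3 | intermediate
16 | [(DBF-1)methyl]zinc chloride | Cl[Zn]Cc2cc(OCc9ccccc9)cc3c2[C@@H](c2cc(OCc9ccccc9)cc(OCc9ccccc9)c2)[C@H](c2ccc(OCc9ccccc9)cc2)O3 | intermediate
17 | (ArF)(DBF-1)methane | Fc1cc(OCc9ccccc9)cc(C2O[C@H](C)[C@@H](C)O2)c1Cc2cc(OCc9ccccc9)cc3c2[C@@H](c2cc(OCc9ccccc9)cc(OCc9ccccc9)c2)[C@H](c2ccc(OCc9ccccc9)cc2)O3 | intermediate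
18 | potassium (ArF)(DBF-1)methanide | [K+].Fc1cc(OCc9ccccc9)cc(C2O[C@H](C)[C@@H](C)O2)c1[CH-]c2cc(OCc9ccccc9)cc3c2[C@@H](c2cc(OCc9ccccc9)cc(OCc9ccccc9)c2)[C@H](c2ccc(OCc9ccccc9)cc2)O3 | intermediate
19 | potassium 1-[4-(benzyloxy)phenyl]-2-(ArF)-2-(DBF-1)ethan-1-olate (interconverting diastereomers at C-1 and C-2) | [K+].[O-]C(c1ccc(OCc9ccccc9)cc1)C(c1c(F)cc(OCc9ccccc9)cc1C1O[C@H](C)[C@@H](C)O1)c2cc(OCc9ccccc9)cc3c2[C@@H](c2cc(OCc9ccccc9)cc(OCc9ccccc9)c2)[C@H](c2ccc(OCc9ccccc9)cc2)O3 | intermediate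
20 | (4R,5R)-2-(DBF-2)-4,5-dimethyl-1,3-dioxolane | c9ccccc9COc1ccc([C@H]2Oc3cc(OCc9ccccc9)cc(C4O[C@H](C)[C@@H](C)O4)c3[C@@H]2c2cc(OCc9ccccc9)cc3c2[C@@H](c2cc(OCc9ccccc9)cc(OCc9ccccc9)c2)[C@H](c2ccc(OCc9ccccc9)cc2)O3)cc1 | intermediate
21 | (2S,3S)-6-(benzyloxy)-2-[4-(benzyloxy)phenyl]-3-(DBF-1)-2,3-dihydro-1-benzofuran-4-carbaldehyde | c9ccccc9COc1ccc([C@H]2Oc3cc(OCc9ccccc9)cc(C=O)c3[C@@H]2c2cc(OCc9ccccc9)cc3c2[C@@H](c2cc(OCc9ccccc9)cc(OCc9ccccc9)c2)[C@H](c2ccc(OCc9ccccc9)cc2)O3)cc1 | intermediate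
22 | (DBF-2)methanol | c9ccccc9COc1ccc([C@H]2Oc3cc(OCc9ccccc9)cc(CO)c3[C@@H]2c2cc(OCc9ccccc9)cc3c2[C@@H](c2cc(OCc9ccccc9)cc(OCc9ccccc9)c2)[C@H](c2ccc(OCc9ccccc9)cc2)O3)cc1 | intermediate
23 | chloro(DBF-2)methane | c9ccccc9COc1ccc([C@H]2Oc3cc(OCc9ccccc9)cc(CCl)c3[C@@H]2c2cc(OCc9ccccc9)cc3c2[C@@H](c2cc(OCc9ccccc9)cc(OCc9ccccc9)c2)[C@H](c2ccc(OCc9ccccc9)cc2)O3)cc1 | intermediate
24 | [(DBF-2)methyl]zinc chloride | c9ccccc9COc1ccc([C@H]2Oc3cc(OCc9ccccc9)cc(C[Zn]Cl)c3[C@@H]2c2cc(OCc9ccccc9)cc3c2[C@@H](c2cc(OCc9ccccc9)cc(OCc9ccccc9)c2)[C@H](c2ccc(OCc9ccccc9)cc2)O3)cc1 | intermediate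
25 | (ArF)(DBF-2)methane | c9ccccc9COc1ccc([C@H]2Oc3cc(OCc9ccccc9)cc(Cc4c(F)cc(OCc9ccccc9)cc4C4O[C@H](C)[C@@H](C)O4)c3[C@@H]2c2cc(OCc9ccccc9)cc3c2[C@@H](c2cc(OCc9ccccc9)cc(OCc9ccccc9)c2)[C@H](c2ccc(OCc9ccccc9)cc2)O3)cc1 | intermediate
26 | potassium (ArF)(DBF-2)methanide | [K+].c9ccccc9COc1ccc([C@H]2Oc3cc(OCc9ccccc9)cc([CH-]c4c(F)cc(OCc9ccccc9)cc4C4O[C@H](C)[C@@H](C)O4)c3[C@@H]2c2cc(OCc9ccccc9)cc3c2[C@@H](c2cc(OCc9ccccc9)cc(OCc9ccccc9)c2)[C@H](c2ccc(OCc9ccccc9)cc2)O3)cc1 | intermediate
27 | potassium 1-[4-(benzyloxy)phenyl]-2-(ArF)-2-(DBF-2)ethan-1-olate (interconverting diastereomers at C-1 and C-2) | [K+].c9ccccc9COc1ccc([C@H]2Oc3cc(OCc9ccccc9)cc(C(C([O-])c5ccc(OCc9ccccc9)cc5)c4c(F)cc(OCc9ccccc9)cc4C4O[C@H](C)[C@@H](C)O4)c3[C@@H]2c2cc(OCc9ccccc9)cc3c2[C@@H](c2cc(OCc9ccccc9)cc(OCc9ccccc9)c2)[C@H](c2ccc(OCc9ccccc9)cc2)O3)cc1 | intermediate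
28 | (4R,5R)-2-(DBF-3)-4,5-dimethyl-1,3-dioxolane | c9ccccc9COc1ccc([C@H]2Oc3cc(OCc9ccccc9)cc([C@@H]4c5c(C6O[C@H](C)[C@@H](C)O6)cc(OCc9ccccc9)cc5O[C@H]4c4ccc(OCc9ccccc9)cc4)c3[C@@H]2c2cc(OCc9ccccc9)cc3c2[C@@H](c2cc(OCc9ccccc9)cc(OCc9ccccc9)c2)[C@H](c2ccc(OCc9ccccc9)cc2)O3)cc1 | intermediate
29 | (2R,3R)-6-(benzyloxy)-2-[4-(benzyloxy)phenyl]-3-(DBF-2)-2,3-dihydro-1-benzofuran-4-carbaldehyde | c9ccccc9COc1ccc([C@H]2Oc3cc(OCc9ccccc9)cc([C@@H]4c5c(C=O)cc(OCc9ccccc9)cc5O[C@H]4c4ccc(OCc9ccccc9)cc4)c3[C@@H]2c2cc(OCc9ccccc9)cc3c2[C@@H](c2cc(OCc9ccccc9)cc(OCc9ccccc9)c2)[C@H](c2ccc(OCc9ccccc9)cc2)O3)cc1 | intermediate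
30 | 3,4-bis(benzyloxy)benzyl chloride | ClCc1ccc(OCc2ccccc2)c(OCc2ccccc2)c1 | starting material
31 | diethyl [3,4-bis(benzyloxy)benzyl]phosphonate | CCOP(=O)(OCC)Cc1ccc(OCc2ccccc2)c(OCc2ccccc2)c1 | intermediate
32 | potassium salt of 31 deprotonated at the benzylic carbon | [K+].CCOP(=O)(OCC)[CH-]c1ccc(OCc2ccccc2)c(OCc2ccccc2)c1 | intermediate
33 | 1,2-bis(benzyloxy)-4-[(E)-2-(DBF-3)ethenyl]benzene (deca-O-benzyl ether of the target) | c9ccccc9COc1ccc([C@H]2Oc3cc(OCc9ccccc9)cc([C@@H]4c5c(/C=C/c6ccc(OCc9ccccc9)c(OCc9ccccc9)c6)cc(OCc9ccccc9)cc5O[C@H]4c4ccc(OCc9ccccc9)cc4)c3[C@@H]2c2cc(OCc9ccccc9)cc3c2[C@@H](c2cc(OCc9ccccc9)cc(OCc9ccccc9)c2)[C@H](c2ccc(OCc9ccccc9)cc2)O3)cc1 | intermediate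
34 | CNP0099535.1, 4-[(E)-2-{(2R,3R)-6-hydroxy-2-(4-hydroxyphenyl)-3-[(2S,3S)-6-hydroxy-2-(4-hydroxyphenyl)-3-{(2R,3R)-3-(3,5-dihydroxyphenyl)-6-hydroxy-2-(4-hydroxyphenyl)-2,3-dihydro-1-benzofuran-4-yl}-2,3-dihydro-1-benzofuran-4-yl]-2,3-dihydro-1-benzofuran-4-yl}ethenyl]benzene-1,2-diol | Oc1ccc([C@H]2Oc3cc(O)cc([C@@H]4c5c(/C=C/c6ccc(O)c(O)c6)cc(O)cc5O[C@H]4c4ccc(O)cc4)c3[C@@H]2c2cc(O)cc3c2[C@@H](c2cc(O)cc(O)c2)[C@H](c2ccc(O)cc2)O3)cc1 | target

**Step count and risks**

Total: 17 steps. Longest linear sequence: 16 steps (steps 1 to 14, 16, 17); step 15 is a side branch and bromide 5 is used three times.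

Steps most likely to fail:

Step 14 (key step). What may go wrong: poor facial discrimination at the new C-3, if the alkoxide diastereomers close faster than they interconvert or the ring-closing transition states differ too little, so that the trans ring forms with the wrong sense relative to the ring-B heterocycle. Fallback: it sets out from 25 and comes back at 29 through 28. The carbanion from 25 (two equivalents of the amide base) is acylated with methyl 4-(benzyloxy)benzoate to give the α,α-diaryl ketone 1-[4-(benzyloxy)phenyl]-2-(ArF)-2-(DBF-2)ethan-1-one F1, whose centre next to the carbonyl is equilibrated with Et3N. Reduction with NaBH4 in THF/MeOH and chromatographic removal of the other diastereomers should give the alcohol (1R,2R)-1-[4-(benzyloxy)phenyl]-2-(ArF)-2-(DBF-2)ethan-1-ol F2. KN(SiMe3)2 in THF/DMF then closes the ring by the known alkoxide SNAr on the fluoroarene to give 28, and the acid treatment of step 14 gives 29. The two stereocentres are thus set in separate, individually adjustable events instead of in one cascade.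

Step 10. What may go wrong: proton transfer from the tertiary C-3–H of the existing dihydrobenzofuran to the amide base or to carbanion 18, followed by E1cB loss of the aryloxide and irreversible ring opening. Fallback: it sets out from 15 and comes back at 21 through 20, and it uses no base stronger than an alkoxide. Chloride 15 is converted into the zinc reagent 16 as in step 9, and this is acylated with 4-(benzyloxy)benzoyl chloride under Pd(PPh3)4 catalysis (Negishi acylation) to give the ketone 1-[4-(benzyloxy)phenyl]-2-(DBF-1)ethan-1-one F3. Palladium-catalysed α-arylation of its enolate with aryl bromide 5 (Pd(OAc)2, SPhos, NaOtBu, toluene, 80 °C) gives the α,α-diaryl ketone 1-[4-(benzyloxy)phenyl]-2-(ArF)-2-(DBF-1)ethan-1-one F4, whose centre next to the carbonyl equilibrates. Reduction with NaBH4 and separation of diastereomers should give the alcohol (1S,2S)-1-[4-(benzyloxy)phenyl]-2-(ArF)-2-(DBF-1)ethan-1-ol F5. NaH in DMF closes the ring by SNAr to 20, and the acid treatment of step 10 gives 21.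

Step 5. What may go wrong: no useful bias from the dioxolane together with co-elution of the two trans diastereomers, so that the absolute configuration is not secured at this stage. Fallback: it sets out from 12, taken as the unseparated mixture with its (2S,3S)-diastereomer, the dioxolane F6, and comes back at 13. The mixture is hydrolysed under the conditions of step 6 to 13 and its enantiomer, the aldehyde F7, and the two are separated by preparative chromatography on a chiral stationary phase; the resolution then rests on a physical separation of enantiomers and not on the auxiliary.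

**Further compounds**

F1 | step 14 | 1-[4-(benzyloxy)phenyl]-2-(ArF)-2-(DBF-2)ethan-1-one (epimers at C-2 interconvert) | c9ccccc9COc1ccc([C@H]2Oc3cc(OCc9ccccc9)cc(C(C(=O)c5ccc(OCc9ccccc9)cc5)c4c(F)cc(OCc9ccccc9)cc4C4O[C@H](C)[C@@H](C)O4)c3[C@@H]2c2cc(OCc9ccccc9)cc3c2[C@@H](c2cc(OCc9ccccc9)cc(OCc9ccccc9)c2)[C@H](c2ccc(OCc9ccccc9)cc2)O3)cc1
F2 | step 14 | (1R,2R)-1-[4-(benzyloxy)phenyl]-2-(ArF)-2-(DBF-2)ethan-1-ol | c9ccccc9COc1ccc([C@H]2Oc3cc(OCc9ccccc9)cc([C@@H]([C@@H](O)c5ccc(OCc9ccccc9)cc5)c4c(F)cc(OCc9ccccc9)cc4C4O[C@H](C)[C@@H](C)O4)c3[C@@H]2c2cc(OCc9ccccc9)cc3c2[C@@H](c2cc(OCc9ccccc9)cc(OCc9ccccc9)c2)[C@H](c2ccc(OCc9ccccc9)cc2)O3)cc1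
F3 | step 10 | 1-[4-(benzyloxy)phenyl]-2-(DBF-1)ethan-1-one | O=C(c1ccc(OCc9ccccc9)cc1)Cc2cc(OCc9ccccc9)cc3c2[C@@H](c2cc(OCc9ccccc9)cc(OCc9ccccc9)c2)[C@H](c2ccc(OCc9ccccc9)cc2)O3
F4 | step 10 | 1-[4-(benzyloxy)phenyl]-2-(ArF)-2-(DBF-1)ethan-1-one (epimers at C-2 interconvert) | O=C(c1ccc(OCc9ccccc9)cc1)C(c1c(F)cc(OCc9ccccc9)cc1C1O[C@H](C)[C@@H](C)O1)c2cc(OCc9ccccc9)cc3c2[C@@H](c2cc(OCc9ccccc9)cc(OCc9ccccc9)c2)[C@H](c2ccc(OCc9ccccc9)cc2)O3
F5 | step 10 | (1S,2S)-1-[4-(benzyloxy)phenyl]-2-(ArF)-2-(DBF-1)ethan-1-ol | c9ccccc9COc1ccc([C@@H](O)[C@H](c3c(F)cc(OCc9ccccc9)cc3C4O[C@H](C)[C@@H](C)O4)c2cc(OCc9ccccc9)cc3c2[C@@H](c2cc(OCc9ccccc9)cc(OCc9ccccc9)c2)[C@H](c2ccc(OCc9ccccc9)cc2)O3)cc1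
F6 | step 5 | (4R,5R)-2-{(2S,3S)-6-(benzyloxy)-2-[4-(benzyloxy)phenyl]-3-[3,5-bis(benzyloxy)phenyl]-2,3-dihydro-1-benzofuran-4-yl}-4,5-dimethyl-1,3-dioxolane | C1(c2cc(OCc9ccccc9)cc3c2[C@H](c2cc(OCc9ccccc9)cc(OCc9ccccc9)c2)[C@@H](c2ccc(OCc9ccccc9)cc2)O3)O[C@H](C)[C@@H](C)O1
F7 | step 5 | (2S,3S)-6-(benzyloxy)-2-[4-(benzyloxy)phenyl]-3-[3,5-bis(benzyloxy)phenyl]-2,3-dihydro-1-benzofuran-4-carbaldehyde | O=Cc2cc(OCc9ccccc9)cc3c2[C@H](c2cc(OCc9ccccc9)cc(OCc9ccccc9)c2)[C@@H](c2ccc(OCc9ccccc9)cc2)O3
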